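The route rests on recognising the C6=C7 trisubstituted olefin, with its hydroxymethyl group on C7, as propargyl alcohol (lactone carbonyl = C1). In step 5 the tail Grignard reagent adds anti across the alkynol magnesium alkoxide under CuI catalysis (C7–C8), and the resulting chelated C6 alkenylmagnesium opens methyl (R)-glycidate at its CH2 carbon (C5–C6). One operation thus joins three components, fixes the 6Z geometry and delivers the C4 stereocentre as an α-hydroxy ester, which is later closed to the butenolide ring through a tetronate. The precursors are the E-homoallylic Grignard reagent from dihydro-β-ionone, propargyl alcohol and the commercial epoxy ester.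

Key step: step 5

Remark: chain positions are numbered from the lactone carbonyl (C1) of the target throughout. The organomagnesium species 8, 11 and 12 are drawn as monomers without solvent or halide bridges, and 8 is carried forward as a titrated ethereal solution.

Step 1
Reactants: 1 dihydro-β-ionone
Product: 3 2-(but-3-yn-1-yl)-1,3,3-trimethylcyclohex-1-ene, via enol phosphate 2 (not isolated)
Conditions: LiN(i-Pr)2 (1.05 equiv.), THF, −78 °C; ClP(O)(OEt)2, −78 °C → rt; then LiN(i-Pr)2 (2.3 equiv.), THF, −78 °C → rt; H2O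
Reagents that add atoms: none
Why: Kinetic deprotonation at the methyl group, O-phosphorylation of the enolate and base-induced elimination of diethyl phosphate from the terminal enol phosphate is the standard conversion of a methyl ketone into a terminal alkyne, and the tetrasubstituted ring olefin is inert to it.

Step 2
Reactants: 3 2-(but-3-yn-1-yl)-1,3,3-trimethylcyclohex-1-ene
Product: 6 (3E)-4-methyl-6-(2,6,6-trimethylcyclohex-1-en-1-yl)hex-3-en-1-ol, via alkenylalane 4 (not isolated), via lithium alanate 5 (not isolated)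
Conditions: Me3Al (2 equiv.), Cp2ZrCl2 (20 mol %), ClCH2CH2Cl, rt; volatiles removed; n-BuLi, hexane, 0 °C; oxirane (3 equiv.), THF, −30 °C → rt; cold 3 M HCl
Reagents that add atoms: trimethylaluminium C[Al](C)C; oxirane C1CO1
Why: Zirconium-catalysed syn-carboalumination puts methyl on the internal and aluminium on the terminal alkyne carbon, and the butyl alanate made from the alkenylalane opens oxirane with retention of olefin geometry, so the E-configured C10=C11 olefin and the two-carbon alcohol arm should arise in one flask.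

Step 3
Reactants: 6 (3E)-4-methyl-6-(2,6,6-trimethylcyclohex-1-en-1-yl)hex-3-en-1-ol
Product: 7 2-[(3E)-6-bromo-3-methylhex-3-en-1-yl]-1,3,3-trimethylcyclohex-1-ene
Conditions: CBr4, PPh3, CH2Cl2, 0 °C
Reagents that add atoms: carbon tetrabromide BrC(Br)(Br)Br
Why: The Appel reaction displaces the primary alkoxyphosphonium group by bromide under neutral conditions, so neither olefin should be isomerised or attacked.

Step 4
Reactants: 7 2-[(3E)-6-bromo-3-methylhex-3-en-1-yl]-1,3,3-trimethylcyclohex-1-ene
Product: 8 (E)-[4-methyl-6-(2,6,6-trimethylcyclohex-1-en-1-yl)hex-3-en-1-yl]magnesium bromide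
Conditions: Mg turnings (BrCH2CH2Br-activated), Et2O, slow addition, gentle reflux; titrated and used as solution
Reagents that add atoms: magnesium [Mg]
Why: Magnesium inserts cleanly into primary homoallylic bromides (Grignard formation), slow addition limits Wurtz coupling, and the open-chain reagent is strongly favoured over its cyclopropylcarbinyl isomer, so the E olefin should be retained.

Step 5
Reactants: 8 (E)-[4-methyl-6-(2,6,6-trimethylcyclohex-1-en-1-yl)hex-3-en-1-yl]magnesium bromide; 9 propargyl alcohol; 10 methyl (R)-glycidate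
Product: 13 methyl (2R,4Z,8E)-2-hydroxy-5-(hydroxymethyl)-9-methyl-11-(2,6,6-trimethylcyclohex-1-en-1-yl)undeca-4,8-dienoate, via magnesium alkoxide 11 (not isolated), via oxamagnesacycle 12 (not isolated)
Conditions: 9, i-PrMgCl (1.0 equiv.), THF–Et2O, −20 °C; 8 (1.2 equiv.), CuI (10 mol %), Et2O, −10 °C → rt; then THF, 10 (1.5 equiv.), −40 → −10 °C; aq. NH4Cl
Reagents that add atoms: none
Why: Proposed new method: the alkyl group of 8 is passed to copper and adds across the triple bond of alkoxide 11 in the anti sense directed by the magnesium alkoxide, the alkyl group ending on the internal carbon (C7) and the metal on the terminal carbon (C6), where it is held as the five-membered oxamagnesacycle 12 cis to the CH2O arm; a second transmetalation to copper then lets this C6 nucleophile displace the epoxide oxygen of 10 at the CH2 carbon (C5) by SN2 attack with retention at the sp2 carbon. The closest known reaction types are the CuI-catalysed anti-carbomagnesiation of propargylic alcohols with trapping of the chelated alkenylmagnesium by iodine, allylic halides or carbonyl compounds, and the copper-catalysed opening of glycidic esters at C3 by alkenyl Grignard reagents, so only the union of the two in one flask is unproven. No ring is closed and no stereocentre is created: the R centre of 13 is that of 10, whose C–O bond at the stereogenic carbon is never broken, and it becomes C4 of the target. The 6Z geometry follows from anti addition, chelation and stereoretentive substitution, which together place C5 cis to the hydroxymethyl group and C8 trans to it. Regioselectivity in the epoxide opening is secured by the unhindered methylene carbon and by the ester, which disfavours SN2 attack at the α-carbon, and chemoselectivity for epoxide over ester by the soft alkenylcopper species at low temperature. Pre-forming 11 with i-PrMgCl spares one equivalent of 8, and the slight excess of 8 consumes every acidic alkyne C–H before 12 accumulates.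

Step 6
Reactants: 13 methyl (2R,4Z,8E)-2-hydroxy-5-(hydroxymethyl)-9-methyl-11-(2,6,6-trimethylcyclohex-1-en-1-yl)undeca-4,8-dienoate
Product: 14 methyl (2R,4Z,8E)-5-{[(tert-butyldimethylsilyl)oxy]methyl}-2-hydroxy-9-methyl-11-(2,6,6-trimethylcyclohex-1-en-1-yl)undeca-4,8-dienoate
Conditions: TBSCl (1.05 equiv.), imidazole, CH2Cl2, −20 → 0 °C
Reagents that add atoms: tert-butyldimethylsilyl chloride CC(C)(C)[Si](C)(C)Cl
Why: Silyl ether formation should be selective because the primary allylic hydroxyl is far more accessible and nucleophilic than the secondary hydroxyl next to the ester.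

Step 7
Reactants: 14 methyl (2R,4Z,8E)-5-{[(tert-butyldimethylsilyl)oxy]methyl}-2-hydroxy-9-methyl-11-(2,6,6-trimethylcyclohex-1-en-1-yl)undeca-4,8-dienoate
Product: 15 methyl (2R,4Z,8E)-2-acetoxy-5-{[(tert-butyldimethylsilyl)oxy]methyl}-9-methyl-11-(2,6,6-trimethylcyclohex-1-en-1-yl)undeca-4,8-dienoate
Conditions: Ac2O, pyridine, DMAP (cat.), CH2Cl2, 0 °C → rt
Reagents that add atoms: acetic anhydride CC(=O)OC(C)=O
Why: DMAP-catalysed acylation of the remaining secondary alcohol uses only amine bases, which are too weak to touch the C4 stereocentre.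

Step 8
Reactants: 15 methyl (2R,4Z,8E)-2-acetoxy-5-{[(tert-butyldimethylsilyl)oxy]methyl}-9-methyl-11-(2,6,6-trimethylcyclohex-1-en-1-yl)undeca-4,8-dienoate
Product: 16 (5R)-5-[(2Z,6E)-3-{[(tert-butyldimethylsilyl)oxy]methyl}-7-methyl-9-(2,6,6-trimethylcyclohex-1-en-1-yl)nona-2,6-dien-1-yl]-4-hydroxyfuran-2(5H)-one
Conditions: LiN(SiMe3)2 (2.3 equiv.), THF, −78 → 0 °C; cold 0.5 M HCl to pH 3; crude acid used directly
Reagents that add atoms: none
Why: In this Dieckmann condensation the acetate enolate attacks the neighbouring methyl ester in a 5-exo-trig closure and the product is at once deprotonated to the lithium tetronate, which drives the cyclisation and shields the C4 hydrogen from exchange.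

Step 9
Reactants: 16 (5R)-5-[(2Z,6E)-3-{[(tert-butyldimethylsilyl)oxy]methyl}-7-methyl-9-(2,6,6-trimethylcyclohex-1-en-1-yl)nona-2,6-dien-1-yl]-4-hydroxyfuran-2(5H)-one
Product: 17 (2R)-2-[(2Z,6E)-3-{[(tert-butyldimethylsilyl)oxy]methyl}-7-methyl-9-(2,6,6-trimethylcyclohex-1-en-1-yl)nona-2,6-dien-1-yl]-5-oxo-2,5-dihydrofuran-3-yl trifluoromethanesulfonate
Conditions: Tf2O (1.2 equiv.), i-Pr2NEt, CH2Cl2, −78 °C
Reagents that add atoms: trifluoromethanesulfonic anhydride O=S(=O)(OS(=O)(=O)C(F)(F)F)C(F)(F)F
Why: O-sulfonylation of the vinylogous acid at low temperature with a hindered amine should give the enol triflate without deprotonating the γ-position that carries the stereocentre.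

Step 10
Reactants: 17 (2R)-2-[(2Z,6E)-3-{[(tert-butyldimethylsilyl)oxy]methyl}-7-methyl-9-(2,6,6-trimethylcyclohex-1-en-1-yl)nona-2,6-dien-1-yl]-5-oxo-2,5-dihydrofuran-3-yl trifluoromethanesulfonate
Product: 18 (5R)-5-[(2Z,6E)-3-{[(tert-butyldimethylsilyl)oxy]methyl}-7-methyl-9-(2,6,6-trimethylcyclohex-1-en-1-yl)nona-2,6-dien-1-yl]-4-(hydroxymethyl)furan-2(5H)-one
Conditions: Bu3SnCH2OH (1.5 equiv.), Pd(PPh3)4 (5 mol %), LiCl (3 equiv.), 1,4-dioxane, 80 °C
Reagents that add atoms: (tributylstannyl)methanol CCCC[Sn](CCCC)(CCCC)CO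
Why: In this Stille coupling the electron-poor enol triflate adds readily to zerovalent palladium and the α-oxygenated carbon of the stannane is transferred in preference to butyl, all under neutral conditions that leave C4 and the silyl ether alone.

Step 11
Reactants: 18 (5R)-5-[(2Z,6E)-3-{[(tert-butyldimethylsilyl)oxy]methyl}-7-methyl-9-(2,6,6-trimethylcyclohex-1-en-1-yl)nona-2,6-dien-1-yl]-4-(hydroxymethyl)furan-2(5H)-one
Product: 19 (6Z)-neomanoalide
Conditions: HF·pyridine, pyridine, THF, 0 °C → rt
Reagents that add atoms: none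
Why: Buffered fluoride cleavage of the primary silyl ether avoids the basic conditions under which the γ-hydrogen of a butenolide can exchange, so the R configuration at C4 and both olefin geometries should reach the target unchanged.

Compound list
1 | dihydro-β-ionone, 4-(2,6,6-trimethylcyclohex-1-en-1-yl)butan-2-one | CC(=O)CCC1=C(C)CCCC1(C)C | starting material
2 | diethyl 4-(2,6,6-trimethylcyclohex-1-en-1-yl)but-1-en-2-yl phosphate | C=C(CCC1=C(C)CCCC1(C)C)OP(=O)(OCC)OCC | intermediate
3 | 2-(but-3-yn-1-yl)-1,3,3-trimethylcyclohex-1-ene | C#CCCC1=C(C)CCCC1(C)C | intermediate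
4 | dimethyl[(1E)-2-methyl-4-(2,6,6-trimethylcyclohex-1-en-1-yl)but-1-en-1-yl]alane | C[Al](C)/C=C(\C)CCC1=C(C)CCCC1(C)C | intermediate
5 | lithium butyl(dimethyl)[(1E)-2-methyl-4-(2,6,6-trimethylcyclohex-1-en-1-yl)but-1-en-1-yl]alanate | [Li+].CCCC[Al-](C)(C)/C=C(\C)CCC1=C(C)CCCC1(C)C | intermediate
6 | (3E)-4-methyl-6-(2,6,6-trimethylcyclohex-1-en-1-yl)hex-3-en-1-ol | OCC/C=C(\C)CCC1=C(C)CCCC1(C)C | intermediate
7 | 2-[(3E)-6-bromo-3-methylhex-3-en-1-yl]-1,3,3-trimethylcyclohex-1-ene | BrCC/C=C(\C)CCC1=C(C)CCCC1(C)C | intermediate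
8 | (E)-[4-methyl-6-(2,6,6-trimethylcyclohex-1-en-1-yl)hex-3-en-1-yl]magnesium bromide | Br[Mg]CC/C=C(\C)CCC1=C(C)CCCC1(C)C | intermediate
9 | propargyl alcohol | C#CCO | starting material
10 | methyl (R)-glycidate, methyl (2R)-oxirane-2-carboxylate | COC(=O)[C@H]1CO1 | starting material
11 | chloromagnesium prop-2-yn-1-olate | C#CCO[Mg]Cl | intermediate
12 | 4-[(3E)-4-methyl-6-(2,6,6-trimethylcyclohex-1-en-1-yl)hex-3-en-1-yl]-2,5-dihydro-1,2-oxamagnesole (ring Mg–O–CH2–C(R)=CH) | [Mg]1OCC(CC/C=C(\C)CCC2=C(C)CCCC2(C)C)=C1 | intermediate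
13 | methyl (2R,4Z,8E)-2-hydroxy-5-(hydroxymethyl)-9-methyl-11-(2,6,6-trimethylcyclohex-1-en-1-yl)undeca-4,8-dienoate | CC1=C(CC/C(C)=C/CC/C(=C/C[C@@H](O)C(=O)OC)CO)C(C)(C)CCC1 | intermediate
14 | methyl (2R,4Z,8E)-5-{[(tert-butyldimethylsilyl)oxy]methyl}-2-hydroxy-9-methyl-11-(2,6,6-trimethylcyclohex-1-en-1-yl)undeca-4,8-dienoate | CC1=C(CC/C(C)=C/CC/C(=C/C[C@@H](O)C(=O)OC)CO[Si](C)(C)C(C)(C)C)C(C)(C)CCC1 | intermediate
15 | methyl (2R,4Z,8E)-2-acetoxy-5-{[(tert-butyldimethylsilyl)oxy]methyl}-9-methyl-11-(2,6,6-trimethylcyclohex-1-en-1-yl)undeca-4,8-dienoate | CC1=C(CC/C(C)=C/CC/C(=C/C[C@@H](OC(C)=O)C(=O)OC)CO[Si](C)(C)C(C)(C)C)C(C)(C)CCC1 | intermediate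
16 | (5R)-5-[(2Z,6E)-3-{[(tert-butyldimethylsilyl)oxy]methyl}-7-methyl-9-(2,6,6-trimethylcyclohex-1-en-1-yl)nona-2,6-dien-1-yl]-4-hydroxyfuran-2(5H)-one | CC1=C(CC/C(C)=C/CC/C(=C/C[C@H]2OC(=O)C=C2O)CO[Si](C)(C)C(C)(C)C)C(C)(C)CCC1 | intermediate
17 | (2R)-2-[(2Z,6E)-3-{[(tert-butyldimethylsilyl)oxy]methyl}-7-methyl-9-(2,6,6-trimethylcyclohex-1-en-1-yl)nona-2,6-dien-1-yl]-5-oxo-2,5-dihydrofuran-3-yl trifluoromethanesulfonate | CC1=C(CC/C(C)=C/CC/C(=C/C[C@H]2OC(=O)C=C2OS(=O)(=O)C(F)(F)F)CO[Si](C)(C)C(C)(C)C)C(C)(C)CCC1 | intermediate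
18 | (5R)-5-[(2Z,6E)-3-{[(tert-butyldimethylsilyl)oxy]methyl}-7-methyl-9-(2,6,6-trimethylcyclohex-1-en-1-yl)nona-2,6-dien-1-yl]-4-(hydroxymethyl)furan-2(5H)-one | CC1=C(CC/C(C)=C/CC/C(=C/C[C@H]2OC(=O)C=C2CO)CO[Si](C)(C)C(C)(C)C)C(C)(C)CCC1 | intermediate
19 | (6Z)-neomanoalide, (5R)-4-(hydroxymethyl)-5-[(2Z,6E)-3-(hydroxymethyl)-7-methyl-9-(2,6,6-trimethylcyclohex-1-en-1-yl)nona-2,6-dien-1-yl]furan-2(5H)-one | CC1=C(CC/C(C)=C/CC/C(=C/C[C@H]2OC(=O)C=C2CO)CO)C(C)(C)CCC1 | target

Total step count: 11 steps.
Longest linear sequence: 11 steps, from 1 to 19; 9 and 10 enter at step 5.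

Steps most likely to fail

1. Step 5 (carries the label). The chelated alkenylmagnesium may pass to copper too slowly at the low temperature that the ester tolerates. Attack at the ester carbonyl, protonation of the C6–metal bond or opening of the epoxide by halide could then compete. The fallback uses known chemistry, sets out from 8 and 9 and returns at 14. The precedented first half is kept: oxamagnesacycle 12, made as in step 5, is quenched with I2 (THF, −40 → 0 °C) to give the vinyl iodide (2Z,5E)-2-(iodomethylidene)-6-methyl-8-(2,6,6-trimethylcyclohex-1-en-1-yl)oct-5-en-1-ol F1, with iodine cis to the hydroxymethyl group. Silylation (TBSCl, imidazole, CH2Cl2) should give its tert-butyldimethylsilyl ether F2. Iodine–magnesium exchange (i-PrMgCl·LiCl, THF, −20 °C → rt) should give, with retention, the alkenylmagnesium chloride F3. This reagent opens 10 at the methylene carbon under CuI catalysis (10 mol %, THF, −40 °C) and should give 14 directly, so step 6 is not needed.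

2. Step 8. Proton exchange at the stereocentre may compete with enolisation of the acetate and erode the configuration at C4, or intermolecular Claisen condensation may overtake ring closure. The fallback sets out from 14 and returns at 16. Ti(OiPr)4-catalysed transesterification in allyl alcohol (70 °C) should give the allyl ester allyl (2R,4Z,8E)-5-{[(tert-butyldimethylsilyl)oxy]methyl}-2-hydroxy-9-methyl-11-(2,6,6-trimethylcyclohex-1-en-1-yl)undeca-4,8-dienoate F4. (Triphenylphosphoranylidene)ketene, Ph3P=C=C=O (THF, 60 °C), adds to the free hydroxyl, and the resulting ester ylide closes onto the allyl ester by intramolecular Wittig olefination without any base. This should give the allyl tetronate (5R)-4-(allyloxy)-5-[(2Z,6E)-3-{[(tert-butyldimethylsilyl)oxy]methyl}-7-methyl-9-(2,6,6-trimethylcyclohex-1-en-1-yl)nona-2,6-dien-1-yl]furan-2(5H)-one F5. Pd(PPh3)4-catalysed allyl transfer to morpholine (THF, rt) then frees tetronic acid 16, so step 7 is not needed.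

3. Step 10. Transfer of the sp3 hydroxymethyl group from tin may be slow, which would let butyl transfer, reduction or hydrolysis of the enol triflate take over. The fallback sets out from 17 and returns at 18. Suzuki–Miyaura coupling with potassium {[(4-methoxybenzyl)oxy]methyl}trifluoroborate, K[PMBOCH2BF3] (Pd(OAc)2, RuPhos, K3PO4, toluene–H2O, 80 °C) should give the 4-methoxybenzyl ether (5R)-5-[(2Z,6E)-3-{[(tert-butyldimethylsilyl)oxy]methyl}-7-methyl-9-(2,6,6-trimethylcyclohex-1-en-1-yl)nona-2,6-dien-1-yl]-4-{[(4-methoxybenzyl)oxy]methyl}furan-2(5H)-one F6. DDQ (CH2Cl2–pH 7 buffer, 0 °C) removes the benzylic ether and returns 18.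

Further compounds
F1 | step 5 | (2Z,5E)-2-(iodomethylidene)-6-methyl-8-(2,6,6-trimethylcyclohex-1-en-1-yl)oct-5-en-1-ol | OC/C(CC/C=C(\C)CCC1=C(C)CCCC1(C)C)=C\I
F2 | step 5 | tert-butyl{[(2Z,5E)-2-(iodomethylidene)-6-methyl-8-(2,6,6-trimethylcyclohex-1-en-1-yl)oct-5-en-1-yl]oxy}dimethylsilane | CC(C)(C)[Si](C)(C)OC/C(CC/C=C(\C)CCC1=C(C)CCCC1(C)C)=C\I
F3 | step 5 | {(1Z,5E)-2-{[(tert-butyldimethylsilyl)oxy]methyl}-6-methyl-8-(2,6,6-trimethylcyclohex-1-en-1-yl)octa-1,5-dien-1-yl}magnesium chloride | CC(C)(C)[Si](C)(C)OC/C(CC/C=C(\C)CCC1=C(C)CCCC1(C)C)=C\[Mg]Cl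
F4 | step 8 | allyl (2R,4Z,8E)-5-{[(tert-butyldimethylsilyl)oxy]methyl}-2-hydroxy-9-methyl-11-(2,6,6-trimethylcyclohex-1-en-1-yl)undeca-4,8-dienoate | CC1=C(CC/C(C)=C/CC/C(=C/C[C@@H](O)C(=O)OCC=C)CO[Si](C)(C)C(C)(C)C)C(C)(C)CCC1
F5 | step 8 | (5R)-4-(allyloxy)-5-[(2Z,6E)-3-{[(tert-butyldimethylsilyl)oxy]methyl}-7-methyl-9-(2,6,6-trimethylcyclohex-1-en-1-yl)nona-2,6-dien-1-yl]furan-2(5H)-one | CC1=C(CC/C(C)=C/CC/C(=C/C[C@H]2OC(=O)C=C2OCC=C)CO[Si](C)(C)C(C)(C)C)C(C)(C)CCC1
F6 | step 10 | (5R)-5-[(2Z,6E)-3-{[(tert-butyldimethylsilyl)oxy]methyl}-7-methyl-9-(2,6,6-trimethylcyclohex-1-en-1-yl)nona-2,6-dien-1-yl]-4-{[(4-methoxybenzyl)oxy]methyl}furan-2(5H)-one | CC1=C(CC/C(C)=C/CC/C(=C/C[C@H]2OC(=O)C=C2COCc3ccc(OC)cc3)CO[Si](C)(C)C(C)(C)C)C(C)(C)CCC1
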